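## Structural features

The target is a diarylmethane. C6 of a 5-hydroxy-7-methoxy-2-methylchromone is joined through one CH2 group to C5 of a (3R)-6,8-dihydroxy-3,7-dimethyl-3,4-dihydroisocoumarin. The isocoumarin benzene ring (C4a, C5, C6, C7, C8, C8a) carries six different substituents; the chromone benzene ring keeps only H8. There is one stereocentre, C3 (R) in the δ-lactone. It has no stereogenic neighbour and is not enolisable, so it can come from the chiral pool and only has to be protected from β-elimination. Fragile groups are the lactone (opened by alkoxides or hot amines), the chromone (Michael acceptor at C2, acidic 2-methyl group, not compatible with amide bases), the electron-rich diarylmethane bridge (cleaved by strong protic acid) and three phenols. The real difficulty is the regiocontrolled construction of the hexasubstituted resorcylate ring, together with differentiating the two chromone oxygens (O5 free and chelated, O7 methylated). The key step uses the 1,3-alternation of oxygen on C1, C8 and C6 of the isocoumarin. This is the pattern of a folded poly-β-carbonyl chain, so the ring can be closed from an open chain by one aldol bond, C4a–C8a, with the C7 methyl and the C5 benzylic arm already on the chain.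

## Logic of the disconnections

19 from 18. The O–CH3 bond at chromone O5 is added in the retrosynthetic direction. A methyl ether at O5 keeps an ortho-hydroxybenzyl halide (and its quinone methide) out of the route and lets both chromone oxygens come from the symmetric 8. The forward step must remove only the methyl group peri to the C4 carbonyl, leaving the O7 methyl and the lactone alone.

18 from 16 (through 17). The lactone bond C1–O2 is cut. In 16, C1 and O8 are tied together as an acetonide and O2 is silylated, so the acid, the 8-phenol and the alcohol are all masked by groups the key step creates or tolerates. One reagent must free the alcohol and let it displace the acetonide oxygen by six-membered acyl transfer, without touching the C3–O bond.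

16 from 14 (through 15). The ring bond C4a–C8a is cut. A benzene ring with six different substituents becomes a linear chain on a dioxinone, with every substituent already placed by chain position. The forward step must favour carbon over oxygen cyclisation and must not eliminate the β-silyloxy group.

14 from 7 and 13. The bond from C5 to the bridging CH2 is cut. This keeps the base-sensitive chromone out of all amide-base steps and makes the route convergent. The forward alkylation must hit the central carbon of the 1,3-diketone, and must do so faster than 7 closes to an arene on its own.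

7 from 3 and 6. The bond C4a–C5 is cut (Claisen disconnection). 3 supplies C8a, C8, C7, C6 and C5, and 6 supplies C4a, C4, C3 and the C3 methyl. The forward step needs the dianion of 3 to react at its terminal carbon, and the acyl donor must not over-add or eliminate silanolate.

3 from 2, and 2 from 1. The bonds C6–C7 (acetyl) and C7–CH3 are cut. Both are γ-functionalisations of a dioxinone dienolate, which is needed to place the C7 methyl before the chain grows. The forward steps need γ- over α-selectivity and C- over O-acylation.

6 from 5, and 5 from 4. No skeletal bond is cut; the amide C–N and the O–Si bond are removed. The chiral-pool ester 4 supplies C3 with the R configuration. The forward steps must not epimerise or eliminate, which the β-position of the stereocentre ensures.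

13 from 12, and 12 from 11. These are functional-group changes at the bridging carbon (C–Br to C–OH to C=O). The aldehyde is the stable storage form of a very electron-rich benzylic position. The hydride must spare the chromone carbonyl and the bromide must be used fresh.

11 from 9 (through 10), and 9 from 8. The pyranone bonds C4a–C4, C4–C3 and O1–C2 are cut, then the C–I bond. Because the two positions ortho to the phenol in 8 are equivalent, the chromone can only form with the formyl group at C6 between the two methoxy groups. The forward annulation must close in the six-membered (chromone) and not the five-membered (aurone) mode.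

## Other disconnections considered

Alternative 1: biomimetic folding of a pentaketide chain into both chromone rings.
- Cut: the chromone benzene bond C4a–C5 and the pyranone bond O1–C2. This unfolds both chromone rings into the linear tetraketo ester A1, which carries the finished, benzyl-protected isocoumarin on its C2 methine.
- Forward key step: a magnesium alkoxide or hydroxide base would drive Claisen closure (the later C4a onto the ester carbon, the later C5) to an acylphloroglucinol. Its phenol oxygen then adds to the terminal ketone and dehydrates to the 5,7-dihydroxychromone A2.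
- In favour: two rings would form in one flask, with the regiochemistry fixed by the chain.
- Better than the chosen plan on one point: O7 could afterwards be methylated selectively because O5 is chelated. This is a milder way to differentiate the two oxygens than the Lewis acid demethylation of step 13.
- Against it here: A1 is a free 3,5,7,9-tetraketo ester with several competing closures (aldol to orsellinate-type rings, pyranones). Its C2 substituent would have to be introduced at the least nucleophilic carbon of a polyanion. The base needed for the Claisen mode would also attack the lactone, which in A2 is not protected by chelation.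
- Comparison: the mechanism is the same family as the chosen aldol (folding of a poly-β-carbonyl chain), so on logic the two are equals. On structure it builds the easier ring last and leaves the hexasubstituted isocoumarin ring unsolved. On step economy it would be longer, because that ring would still need a step like step 11 earlier on. The endgame (methylation, hydrogenolysis) equals the two steps of the chosen plan.

Alternative 2: late three-component carbonylative annulation of the pyranone ring.
- Cut: C4a–C4, C4–C3 and O1–C2 of the pyranone, leading back to the iodophenol A3, which already contains the diarylmethane and the isocoumarin.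
- Forward key step: the same palladium-catalysed carbonylation/alkyne coupling/cyclisation as step 7 of the chosen plan, run on A3, would give the chromone A4.
- In favour: no polyketone is handled late, and the reaction type is the same as step 7, so in reliability of the bond-forming event the two plans are equal.
- Better than the chosen plan on one point: the endgame could be one step, since a single Lewis acid dealkylation of the type of step 13 might remove both benzyl groups and the peri methyl group.
- Against it here: hot secondary amine under pressure would meet the unchelated lactone of A3 and could open it by aminolysis. The iodide in A3 is flanked on both sides and sits next to a bulky benzylic arm.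
- Comparison: the alternative differs from the chosen plan in timing, not in chemistry; the chosen plan runs the annulation on the small, robust 9. On structure the alternative does nothing for the hexasubstituted ring, which would still have to be made and then joined to the phloroglucinol unit. The step count before A3 would therefore exceed that of the chosen route.

Alternative 3: photochemical vinylketene–siloxyalkyne benzannulation on the preformed lactone.
- Cut: C7–C8, C5–C6 and C8–C8a of the isocoumarin benzene ring, leading back to the diazo ketone A5 (a chiral dihydropyranone) and the siloxyalkyne A6.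
- Forward key step: photolysis of A5 would trigger a Wolff rearrangement to a vinylketene. This adds A6 by [2+2] cycloaddition; four-electron ring opening and six-electron closure would then give the phenol A7.
- In favour: all six substituents are placed by the mechanism under neutral conditions, and O6 and O8 emerge differentiated.
- Better than the chosen plan on one point: the lactone and C3 are in place before the arene forms, so no lactonisation step and no C- versus O-cyclisation question arise.
- Against it here: the carbene carbon of A5 carries a benzylic CH2, so 1,2-hydrogen shift to an enone could compete with the Wolff rearrangement. The chromone absorbs in the same region and can undergo its own photochemistry. A5 needs a diazo transfer under basic conditions in the presence of the chromone, after a multistep synthesis of the acyl dihydropyranone.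
- Comparison: on structure both plans attack the right ring, and this one forms three bonds where the chosen one forms one. On mechanism it is pericyclic and neutral where the chosen one is ionic and base-mediated. On step economy the post-key steps are equal (desilylation and demethylation, two steps), but the route to A5 would be clearly longer than the route to 14.

Key step: step 11

Remark on the chemistry: compounds 3, 7, 14 and 15 contain sp3 carbons (the later C7, C5 and C4a) that become arene carbons in step 11. They are used as mixtures of epimers and keto–enol tautomers and are drawn without configuration at those carbons.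

Structure check: 14 and 16 differ by exactly one H2O, the chain atoms of 14 map one-to-one onto C1–C8a of 19, and C3 is R in 4, 14, 16 and 19. No structure needed correction. The design changes are the acyl donor (amide 6 in place of an acyl imidazole) and the route to 13.

## Route

Step 1
Reactants: 1 2,2,6-trimethyl-4H-1,3-dioxin-4-one
Product: 2 6-ethyl-2,2-dimethyl-4H-1,3-dioxin-4-one
Conditions: LiN(iPr)2, THF, −78 °C; MeI, DMPU, −78 → −30 °C
Reagents that add atoms: iodomethane, CI
Why: γ-Alkylation of the lithium dienolate of the dioxinone (vinylogous enolate alkylation); the polar cosolvent directs the soft electrophile to the terminal carbon, and stoichiometry at low temperature limits the reaction to one methyl group.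

Step 2
Reactants: 2 6-ethyl-2,2-dimethyl-4H-1,3-dioxin-4-one
Product: 3 2,2-dimethyl-6-(3-oxobutan-2-yl)-4H-1,3-dioxin-4-one (racemic)
Conditions: LiN(SiMe3)2, THF, −78 °C (dienolate in twofold excess); AcCl, −78 °C; aq. NH4Cl
Reagents that add atoms: acetyl chloride, CC(=O)Cl
Why: Crossed Claisen-type C-acylation of the vinylogous lithium enolate at its γ-carbon, the standard entry to keto-dioxinones; the excess dienolate absorbs the proton of the more acidic product.

Step 3
Reactants: 4 methyl (R)-3-hydroxybutanoate
Product: 5 methyl (R)-3-[(tert-butyldimethylsilyl)oxy]butanoate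
Conditions: TBSCl, imidazole, DMF, rt
Reagents that add atoms: tert-butyldimethylsilyl chloride, CC(C)(C)[Si](C)(C)Cl
Why: Silylation of a secondary alcohol; the stereocentre is not involved and stays R.

Step 4
Reactants: 5 methyl (R)-3-[(tert-butyldimethylsilyl)oxy]butanoate
Product: 6 (R)-3-[(tert-butyldimethylsilyl)oxy]-N-methoxy-N-methylbutanamide
Conditions: MeNH(OMe)·HCl, iPrMgCl, THF, −20 → 0 °C
Reagents that add atoms: N,O-dimethylhydroxylamine hydrochloride, CNOC.Cl
Why: Direct ester-to-Weinreb-amide exchange by the chloromagnesium amide formed in the flask; the cold, short exposure avoids β-elimination, and C3 has no acidic hydrogen.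

Step 5
Reactants: 3 2,2-dimethyl-6-(3-oxobutan-2-yl)-4H-1,3-dioxin-4-one; 6 (R)-3-[(tert-butyldimethylsilyl)oxy]-N-methoxy-N-methylbutanamide
Product: 7 6-[(7R)-7-[(tert-butyldimethylsilyl)oxy]-3,5-dioxooctan-2-yl]-2,2-dimethyl-4H-1,3-dioxin-4-one
Conditions: LiN(iPr)2 (2 equiv on 3; 3 in excess over 6), THF, −78 °C; then 6, −78 → −30 °C; aq. NH4Cl
Reagents that add atoms: none
Why: Claisen-type acylation of the keto-dioxinone dianion at its terminal, last-formed and most nucleophilic carbon; the chelated tetrahedral adduct of the Weinreb amide persists until the quench, so neither double addition nor in-flask enolisation of the product occurs. 7 is expected mainly as enol tautomers.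

Step 6
Reactants: 8 4-hydroxy-2,6-dimethoxybenzaldehyde
Product: 9 4-hydroxy-3-iodo-2,6-dimethoxybenzaldehyde
Conditions: N-iodosuccinimide (1.0 equiv), CF3CO2H (cat.), MeCN, 0 °C → rt
Reagents that add atoms: N-iodosuccinimide, O=C1CCC(=O)N1I
Why: Electrophilic aromatic iodination ortho to the phenol; the two free positions are equivalent by symmetry, so only the degree of iodination has to be held by stoichiometry.

Step 7
Reactants: 9 4-hydroxy-3-iodo-2,6-dimethoxybenzaldehyde
Product: 11 5,7-dimethoxy-2-methyl-4-oxo-4H-chromene-6-carbaldehyde, via ynone 10 (not isolated)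
Conditions: propyne, CO (20 atm), PdCl2(PPh3)2 (cat.), Et2NH, 110 °C, autoclave
Reagents that add atoms: propyne, CC#C; carbon monoxide, [C-]#[O+]
Why: Carbonylative Sonogashira-type coupling and cyclisation: zerovalent palladium formed in the flask inserts into the C–I bond, CO insertion gives the aroylpalladium species, and coupling with propyne gives ynone 10. The neighbouring phenol then closes by amine-promoted 6-endo oxa-Michael addition; the secondary amine as solvent is what steers the closure to the chromone and away from the 5-exo aurone.

Step 8
Reactants: 11 5,7-dimethoxy-2-methyl-4-oxo-4H-chromene-6-carbaldehyde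
Product: 12 6-(hydroxymethyl)-5,7-dimethoxy-2-methyl-4H-chromen-4-one
Conditions: NaBH4, MeOH/CH2Cl2, 0 °C
Reagents that add atoms: none
Why: Chemoselective borohydride reduction; the aldehyde is much more electrophilic than the vinylogous-ester carbonyl of the chromone at 0 °C.

Step 9
Reactants: 12 6-(hydroxymethyl)-5,7-dimethoxy-2-methyl-4H-chromen-4-one
Product: 13 6-(bromomethyl)-5,7-dimethoxy-2-methyl-4H-chromen-4-one
Conditions: PBr3, CH2Cl2, 0 °C; crude bromide used at once
Reagents that add atoms: phosphorus tribromide, BrP(Br)Br
Why: Conversion of a benzylic alcohol into the bromide through its phosphite ester; the two ortho methoxy groups make the bromide very reactive, so it is not stored.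

Step 10
Reactants: 7 6-[(7R)-7-[(tert-butyldimethylsilyl)oxy]-3,5-dioxooctan-2-yl]-2,2-dimethyl-4H-1,3-dioxin-4-one; 13 6-(bromomethyl)-5,7-dimethoxy-2-methyl-4H-chromen-4-one
Product: 14 6-[(7R)-7-[(tert-butyldimethylsilyl)oxy]-4-[(5,7-dimethoxy-2-methyl-4-oxo-4H-chromen-6-yl)methyl]-3,5-dioxooctan-2-yl]-2,2-dimethyl-4H-1,3-dioxin-4-one
Conditions: K2CO3 (1.1 equiv), 13 (1.2 equiv), acetone, 0 °C → rt; pH 5 buffer work-up
Reagents that add atoms: none
Why: C-Alkylation of the potassium enolate of a 1,3-diketone with a reactive benzylic bromide; the central carbon C5 is the most acidic site (between two ketones, whereas C7 is tertiary and flanked by only one ketone), so one equivalent of mild base selects it. Low temperature, excess electrophile and a slightly acidic work-up keep the base-induced ring closure of 7 behind the alkylation.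

Step 11
Reactants: 14 6-[(7R)-7-[(tert-butyldimethylsilyl)oxy]-4-[(5,7-dimethoxy-2-methyl-4-oxo-4H-chromen-6-yl)methyl]-3,5-dioxooctan-2-yl]-2,2-dimethyl-4H-1,3-dioxin-4-one
Product: 16 5-[(2R)-2-[(tert-butyldimethylsilyl)oxy]propyl]-6-[(5,7-dimethoxy-2-methyl-4-oxo-4H-chromen-6-yl)methyl]-7-hydroxy-2,2,8-trimethyl-4H-1,3-benzodioxin-4-one, via cyclic aldol 15 (not isolated)
Conditions: Et3N, CH2Cl2, rt
Reagents that add atoms: none
Why: Triethylamine reversibly removes the C7 hydrogen to give the vinylogous enolate that runs through the dioxinone C8=C8a bond into the C1 carbonyl; its C8a carbon adds to the C4a ketone, forming bond C4a–C8a and the cyclic aldol 15. This is the intramolecular aldol condensation known for diketo-dioxinones in biomimetic resorcylate synthesis, and the ring C4a–C5–C6–C7–C8–C8a closes in the 6-(enolendo)-exo-trig mode, with the reacting enol double bond C7=C8 inside the new ring and the attacked C=O outside it. E1cB loss of the C4a hydroxyl and enolisation of the C6 ketone then give the benzene ring, so aromatisation drives the sequence to completion and removes the stereocentres at C5, C7 and C4a; no new stereocentre is formed, and C3, which is β to the ketone and not enolisable, stays R. The step needs carbon over oxygen cyclisation: an amine in an aprotic solvent raises the carbon nucleophile without acid activation of the acetal-bearing carbon C8, which attack by an enol oxygen (leading to a pyranone) would need, and at room temperature the dioxinone does not open to an acylketene. Of the possible carbon–carbon closures only C8a onto C4a gives a six-membered ring that can lose water to an arene with this oxygen pattern. The C7 methyl and the C5 chromonylmethyl group arrive with the chain, so the hexasubstituted ring needs no aromatic substitution, and the weak base leaves the chromone, the silyl ether and the β-silyloxy ketone intact.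

Step 12
Reactants: 16 5-[(2R)-2-[(tert-butyldimethylsilyl)oxy]propyl]-6-[(5,7-dimethoxy-2-methyl-4-oxo-4H-chromen-6-yl)methyl]-7-hydroxy-2,2,8-trimethyl-4H-1,3-benzodioxin-4-one
Product: 18 (3R)-5-[(5,7-dimethoxy-2-methyl-4-oxo-4H-chromen-6-yl)methyl]-6,8-dihydroxy-3,7-dimethyl-3,4-dihydro-1H-isochromen-1-one, via desilylated alcohol 17 (not isolated)
Conditions: Bu4NF (3 equiv), THF, 0 °C → rt; aq. NH4Cl
Reagents that add atoms: none
Why: Fluoride cleaves the Si–O bond and the resulting alkoxide attacks the acetonide-activated carbonyl in a 6-exo-trig acyl transfer (benzodioxinone opening by an alkoxide); the departing hemiketal oxygen collapses irreversibly to acetone and the C8 phenoxide. The C3–O bond is never broken, so the R configuration is retained.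

Step 13
Reactants: 18 (3R)-5-[(5,7-dimethoxy-2-methyl-4-oxo-4H-chromen-6-yl)methyl]-6,8-dihydroxy-3,7-dimethyl-3,4-dihydro-1H-isochromen-1-one
Product: 19 (3R)-6,8-dihydroxy-5-[(5-hydroxy-7-methoxy-2-methyl-4-oxo-4H-chromen-6-yl)methyl]-3,7-dimethyl-3,4-dihydro-1H-isochromen-1-one
Conditions: BCl3 (excess), CH2Cl2, −78 → 0 °C; aq. NaHCO3
Reagents that add atoms: none
Why: Chelation-controlled Lewis acid ether cleavage: boron binds between the chromone C4 carbonyl and the peri O5, and chloride removes that methyl group. The O7 methyl lacks this activation and the lactone is inert at this temperature.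

## Compound list

1 | 2,2,6-trimethyl-4H-1,3-dioxin-4-one | CC1=CC(=O)OC(C)(C)O1 | starting material
2 | 6-ethyl-2,2-dimethyl-4H-1,3-dioxin-4-one | CCC1=CC(=O)OC(C)(C)O1 | intermediate
3 | 2,2-dimethyl-6-(3-oxobutan-2-yl)-4H-1,3-dioxin-4-one (racemic) | CC(=O)C(C)C1=CC(=O)OC(C)(C)O1 | intermediate
4 | methyl (R)-3-hydroxybutanoate | C[C@@H](O)CC(=O)OC | starting material
5 | methyl (R)-3-[(tert-butyldimethylsilyl)oxy]butanoate | C[C@H](CC(=O)OC)O[Si](C)(C)C(C)(C)C | intermediate
6 | (R)-3-[(tert-butyldimethylsilyl)oxy]-N-methoxy-N-methylbutanamide | C[C@H](CC(=O)N(C)OC)O[Si](C)(C)C(C)(C)C | intermediate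
7 | 6-[(7R)-7-[(tert-butyldimethylsilyl)oxy]-3,5-dioxooctan-2-yl]-2,2-dimethyl-4H-1,3-dioxin-4-one (epimers at chain C2) | C[C@H](CC(=O)CC(=O)C(C)C1=CC(=O)OC(C)(C)O1)O[Si](C)(C)C(C)(C)C | intermediate
8 | 4-hydroxy-2,6-dimethoxybenzaldehyde | COc1cc(O)cc(OC)c1C=O | starting material
9 | 4-hydroxy-3-iodo-2,6-dimethoxybenzaldehyde | COc1cc(O)c(I)c(OC)c1C=O | intermediate
10 | 3-(but-2-ynoyl)-4-hydroxy-2,6-dimethoxybenzaldehyde | CC#CC(=O)c1c(O)cc(OC)c(C=O)c1OC | intermediate
11 | 5,7-dimethoxy-2-methyl-4-oxo-4H-chromene-6-carbaldehyde | Cc1cc(=O)c2c(OC)c(C=O)c(OC)cc2o1 | intermediate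
12 | 6-(hydroxymethyl)-5,7-dimethoxy-2-methyl-4H-chromen-4-one | Cc1cc(=O)c2c(OC)c(CO)c(OC)cc2o1 | intermediate
13 | 6-(bromomethyl)-5,7-dimethoxy-2-methyl-4H-chromen-4-one | Cc1cc(=O)c2c(OC)c(CBr)c(OC)cc2o1 | intermediate
14 | 6-[(7R)-7-[(tert-butyldimethylsilyl)oxy]-4-[(5,7-dimethoxy-2-methyl-4-oxo-4H-chromen-6-yl)methyl]-3,5-dioxooctan-2-yl]-2,2-dimethyl-4H-1,3-dioxin-4-one (epimers at chain C2 and C4) | C[C@H](CC(=O)C(Cc1c(OC)cc2oc(C)cc(=O)c2c1OC)C(=O)C(C)C1=CC(=O)OC(C)(C)O1)O[Si](C)(C)C(C)(C)C | intermediate
15 | 5-[(2R)-2-[(tert-butyldimethylsilyl)oxy]propyl]-6-[(5,7-dimethoxy-2-methyl-4-oxo-4H-chromen-6-yl)methyl]-5-hydroxy-2,2,8-trimethyl-5,6-dihydro-4H-1,3-benzodioxine-4,7(8H)-dione (diastereomer mixture) | C[C@H](CC1(O)C(Cc2c(OC)cc3oc(C)cc(=O)c3c2OC)C(=O)C(C)C2=C1C(=O)OC(C)(C)O2)O[Si](C)(C)C(C)(C)C | intermediate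
16 | 5-[(2R)-2-[(tert-butyldimethylsilyl)oxy]propyl]-6-[(5,7-dimethoxy-2-methyl-4-oxo-4H-chromen-6-yl)methyl]-7-hydroxy-2,2,8-trimethyl-4H-1,3-benzodioxin-4-one | C[C@H](Cc1c(Cc2c(OC)cc3oc(C)cc(=O)c3c2OC)c(O)c(C)c2OC(C)(C)OC(=O)c12)O[Si](C)(C)C(C)(C)C | intermediate
17 | 6-[(5,7-dimethoxy-2-methyl-4-oxo-4H-chromen-6-yl)methyl]-7-hydroxy-5-[(2R)-2-hydroxypropyl]-2,2,8-trimethyl-4H-1,3-benzodioxin-4-one | C[C@@H](O)Cc1c(Cc2c(OC)cc3oc(C)cc(=O)c3c2OC)c(O)c(C)c2OC(C)(C)OC(=O)c12 | intermediate
18 | (3R)-5-[(5,7-dimethoxy-2-methyl-4-oxo-4H-chromen-6-yl)methyl]-6,8-dihydroxy-3,7-dimethyl-3,4-dihydro-1H-isochromen-1-one | COc1cc2oc(C)cc(=O)c2c(OC)c1Cc1c(O)c(C)c(O)c2c1C[C@@H](C)OC2=O | intermediate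
19 | (3R)-6,8-dihydroxy-5-[(5-hydroxy-7-methoxy-2-methyl-4-oxo-4H-chromen-6-yl)methyl]-3,7-dimethyl-3,4-dihydro-1H-isochromen-1-one | COc1cc2oc(C)cc(=O)c2c(O)c1Cc1c(O)c(C)c(O)c2c1C[C@@H](C)OC2=O | target

## Step count and least certain steps

Total: 13 steps. Longest linear sequence: 8 steps (8 → 9 → 11 → 12 → 13 → 14 → 16 → 18 → 19; steps 6 to 13). The dioxinone branch (steps 1, 2, 5) and the chiral branch (steps 3, 4, 5) each join after three steps.

Step 11 (key step). The most likely failure is attack of an enol oxygen on the acetal-bearing carbon C8, giving a pyranone. A slow aldol at the crowded C4a ketone, now flanked by substituted C5 and the side chain, would give this pathway and silanolate elimination more time. The fallback sets out from 14 and changes the nucleophile. Heating 14 in toluene with methanol opens the dioxinone by retro-[4+2] to an acylketene, which methanol traps as methyl (9R)-9-[(tert-butyldimethylsilyl)oxy]-6-[(5,7-dimethoxy-2-methyl-4-oxo-4H-chromen-6-yl)methyl]-4-methyl-3,5,7-trioxodecanoate F1. In F1 the C8 carbon carries no leaving group and C8a is a readily deprotonated β-keto ester carbon. Cs2CO3 in methanol followed by acetic acid should then effect aldol closure and dehydration to methyl 3-[(2R)-2-[(tert-butyldimethylsilyl)oxy]propyl]-4-[(5,7-dimethoxy-2-methyl-4-oxo-4H-chromen-6-yl)methyl]-2,6-dihydroxy-5-methylbenzoate… more precisely the methyl resorcylate F2. Bu4NF would desilylate F2 and close the lactone with loss of methanol, rejoining the route at 18.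

Step 10. The most likely failure is base-induced ring closure of 7 before it is alkylated, with O-alkylation of the enolate as a second loss; the base that forms the enolate is also the trigger for the aldol. The fallback sets out from 7 and accepts that closure. Et3N in CH2Cl2 should turn 7 into 5-[(2R)-2-[(tert-butyldimethylsilyl)oxy]propyl]-7-hydroxy-2,2,8-trimethyl-4H-1,3-benzodioxin-4-one F3. Its single free ring position (the later C5) is ortho to the phenol and para to the acetal oxygen. Friedel–Crafts benzylation of F3 with alcohol 12 under catalytic Sc(OTf)3 in CH2Cl2 at −20 → 0 °C would give 16, where the route is rejoined. Step 9 is then not needed, and the arene still comes from the same dioxinone aldol.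

Step 7. The most likely failures are capture of the aroylpalladium species by diethylamine (amide formation), 5-exo closure to an aurone, or slow oxidative addition at an iodide flanked on both sides. The fallback sets out from 9 and builds the pyranone by condensation chemistry. Stille coupling with tributyl(1-ethoxyvinyl)stannane (PdCl2(PPh3)2, toluene, 100 °C) would give 3-(1-ethoxyvinyl)-4-hydroxy-2,6-dimethoxybenzaldehyde F4. Dilute HCl on work-up hydrolyses it to 3-acetyl-4-hydroxy-2,6-dimethoxybenzaldehyde F5. Heating F5 with N,N-dimethylacetamide dimethyl acetal gives the enaminone 3-[(2E)-3-(dimethylamino)but-2-enoyl]-4-hydroxy-2,6-dimethoxybenzaldehyde F6, which closes in acetic acid with loss of dimethylamine to 11.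

Step 2. The most likely failure is O-acylation or α-acylation of the dienolate, which is more hindered than the parent because its γ-carbon is secondary. The fallback sets out from 2 and replaces acylation by aldol addition and oxidation. The lithium dienolate of 2 adds to acetaldehyde at −78 °C to give 6-(3-hydroxybutan-2-yl)-2,2-dimethyl-4H-1,3-dioxin-4-one F7, and Dess–Martin periodinane oxidises F7 to 3.

Step 5. The most likely failure is proton transfer from 6 to the dianion in place of addition, followed by loss of silanolate from the deprotonated amide, or incomplete formation of the dianion. The fallback sets out from 5 and uses a more electrophilic partner. iBu2AlH at −78 °C reduces 5 to (R)-3-[(tert-butyldimethylsilyl)oxy]butanal F8. Aldol addition of the dianion of 3 to F8 gives 6-[(7R)-7-[(tert-butyldimethylsilyl)oxy]-5-hydroxy-3-oxooctan-2-yl]-2,2-dimethyl-4H-1,3-dioxin-4-one F9, and Dess–Martin periodinane oxidises F9 to 7.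

## Further compounds

F1 | step 11 | methyl (9R)-9-[(tert-butyldimethylsilyl)oxy]-6-[(5,7-dimethoxy-2-methyl-4-oxo-4H-chromen-6-yl)methyl]-4-methyl-3,5,7-trioxodecanoate | COC(=O)CC(=O)C(C)C(=O)C(Cc1c(OC)cc2oc(C)cc(=O)c2c1OC)C(=O)C[C@@H](C)O[Si](C)(C)C(C)(C)C
F2 | step 11 | methyl resorcylate: methyl 2-[(2R)-2-[(tert-butyldimethylsilyl)oxy]propyl]-3-[(5,7-dimethoxy-2-methyl-4-oxo-4H-chromen-6-yl)methyl]-4,6-dihydroxy-5-methylbenzoate | COC(=O)c1c(O)c(C)c(O)c(Cc2c(OC)cc3oc(C)cc(=O)c3c2OC)c1C[C@@H](C)O[Si](C)(C)C(C)(C)C
F3 | step 10 | 5-[(2R)-2-[(tert-butyldimethylsilyl)oxy]propyl]-7-hydroxy-2,2,8-trimethyl-4H-1,3-benzodioxin-4-one | C[C@H](Cc1cc(O)c(C)c2OC(C)(C)OC(=O)c12)O[Si](C)(C)C(C)(C)C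
F4 | step 7 | 3-(1-ethoxyvinyl)-4-hydroxy-2,6-dimethoxybenzaldehyde | CCOC(=C)c1c(O)cc(OC)c(C=O)c1OC
F5 | step 7 | 3-acetyl-4-hydroxy-2,6-dimethoxybenzaldehyde | CC(=O)c1c(O)cc(OC)c(C=O)c1OC
F6 | step 7 | 3-[(2E)-3-(dimethylamino)but-2-enoyl]-4-hydroxy-2,6-dimethoxybenzaldehyde | CN(C)/C(C)=C/C(=O)c1c(O)cc(OC)c(C=O)c1OC
F7 | step 2 | 6-(3-hydroxybutan-2-yl)-2,2-dimethyl-4H-1,3-dioxin-4-one (diastereomer mixture) | CC(O)C(C)C1=CC(=O)OC(C)(C)O1
F8 | step 5 | (R)-3-[(tert-butyldimethylsilyl)oxy]butanal | C[C@H](CC=O)O[Si](C)(C)C(C)(C)C
F9 | step 5 | 6-[(7R)-7-[(tert-butyldimethylsilyl)oxy]-5-hydroxy-3-oxooctan-2-yl]-2,2-dimethyl-4H-1,3-dioxin-4-one (diastereomer mixture) | C[C@H](CC(O)CC(=O)C(C)C1=CC(=O)OC(C)(C)O1)O[Si](C)(C)C(C)(C)C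
A1 | alternative 1 | methyl 2-{[(3R)-6,8-bis(benzyloxy)-3,7-dimethyl-1-oxo-3,4-dihydro-1H-isochromen-5-yl]methyl}-3,5,7,9-tetraoxodecanoate | COC(=O)C(Cc1c(OCc2ccccc2)c(C)c(OCc2ccccc2)c2c1C[C@@H](C)OC2=O)C(=O)CC(=O)CC(=O)CC(C)=O
A2 | alternative 1 | (3R)-6,8-bis(benzyloxy)-5-[(5,7-dihydroxy-2-methyl-4-oxo-4H-chromen-6-yl)methyl]-3,7-dimethyl-3,4-dihydro-1H-isochromen-1-one | Cc1cc(=O)c2c(O)c(Cc3c(OCc4ccccc4)c(C)c(OCc4ccccc4)c4c3C[C@@H](C)OC4=O)c(O)cc2o1
A3 | alternative 2 | (3R)-6,8-bis(benzyloxy)-5-[(4-hydroxy-3-iodo-2,6-dimethoxyphenyl)methyl]-3,7-dimethyl-3,4-dihydro-1H-isochromen-1-one | COc1cc(O)c(I)c(OC)c1Cc1c(OCc2ccccc2)c(C)c(OCc2ccccc2)c2c1C[C@@H](C)OC2=O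
A4 | alternative 2 | (3R)-6,8-bis(benzyloxy)-5-[(5,7-dimethoxy-2-methyl-4-oxo-4H-chromen-6-yl)methyl]-3,7-dimethyl-3,4-dihydro-1H-isochromen-1-one | COc1cc2oc(C)cc(=O)c2c(OC)c1Cc1c(OCc3ccccc3)c(C)c(OCc3ccccc3)c2c1C[C@@H](C)OC2=O
A5 | alternative 3 | (6R)-4-[2-diazo-3-(5,7-dimethoxy-2-methyl-4-oxo-4H-chromen-6-yl)propanoyl]-6-methyl-5,6-dihydro-2H-pyran-2-one | C[C@@H]1CC(C(=O)C(=[N+]=[N-])Cc2c(OC)cc3oc(C)cc(=O)c3c2OC)=CC(=O)O1
A6 | alternative 3 | triisopropyl(prop-1-yn-1-yloxy)silane | CC#CO[Si](C(C)C)(C(C)C)C(C)C
A7 | alternative 3 | (3R)-5-[(5,7-dimethoxy-2-methyl-4-oxo-4H-chromen-6-yl)methyl]-8-hydroxy-3,7-dimethyl-6-[(triisopropylsilyl)oxy]-3,4-dihydro-1H-isochromen-1-one | C[C@@H]1Cc2c(Cc3c(OC)cc4oc(C)cc(=O)c4c3OC)c(O[Si](C(C)C)(C(C)C)C(C)C)c(C)c(O)c2C(=O)O1
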